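**Retrosynthetic overview**
- The pyrrole is the only ring and is formed last by a Barton–Zard annulation. The C2–C3 bond comes from an intermolecular Michael addition of methyl isocyanoacetate to (E)-1-nitropentacos-1-ene; the C4–C5 bond comes from ring closure of the nitronate onto the isocyanide carbon, followed by loss of nitrite.
- The nitroalkene is released in the flask from 1-nitropentacosan-2-yl acetate. The nitro alcohol behind it is disconnected at C1–C2 by a Henry (nitroaldol) reaction of tetracosanal with nitromethane.
- Tetracosanal comes from tetracosan-1-ol, which comes from commercial tetracosanoic acid (lignoceric acid).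

Assumption: the target has no stereocentre (it is achiral), so it is made exactly as drawn; the transient stereocentres of the nitro alcohol, its acetate and the annulation intermediates are carried as racemates and disappear on aromatisation.

**Step 1**
Reactants: 1 tetracosanoic acid (lignoceric acid)
Product: 2 tetracosan-1-ol
Conditions: LiAlH4 (2 equiv), THF, reflux; Fieser work-up
Reagents that add atoms: none
Why: LiAlH4 hydride reduction of a carboxylic acid goes fully to the primary alcohol, and hot THF keeps the waxy C24 chain dissolved; no stereocentre is formed.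

**Step 2**
Reactants: 2 tetracosan-1-ol
Product: 3 tetracosanal
Conditions: TEMPO (10 mol %), PhI(OAc)2 (1.1 equiv), CH2Cl2, 30–35 °C
Reagents that add atoms: none
Why: TEMPO/oxoammonium-catalysed alcohol oxidation under anhydrous conditions stops at the aldehyde without over-oxidation, and warm CH2Cl2 dissolves the long-chain alcohol.

**Step 3**
Reactants: 3 tetracosanal, 4 nitromethane
Product: 5 rac-1-nitropentacosan-2-ol
Conditions: MeNO2 (10 equiv), KOt-Bu (10 mol %), THF/t-BuOH 1:1, 0 → 30 °C; AcOH quench
Reagents that add atoms: none
Why: In this Henry (nitroaldol) reaction the nitronate of nitromethane adds to the unhindered aldehyde, with excess nitromethane and only catalytic base suppressing retro-addition and aldehyde self-aldol, and the new carbinol centre is formed racemic, which does not matter because it is destroyed in step 5.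

**Step 4**
Reactants: 5 rac-1-nitropentacosan-2-ol
Product: 6 rac-1-nitropentacosan-2-yl acetate
Conditions: Ac2O (1.5 equiv), conc. H2SO4 (cat.), CH2Cl2, 0 °C → rt
Reagents that add atoms: acetic anhydride CC(=O)OC(C)=O
Why: Acid-catalysed O-acetylation of the secondary alcohol gives a stable, storable nitroalkene precursor, and the acidic medium avoids premature elimination and polymerisation; the stereocentre is untouched and still racemic.

**Step 5**
Reactants: 6 rac-1-nitropentacosan-2-yl acetate, 7 methyl isocyanoacetate
Product: 12 methyl 3-tricosyl-1H-pyrrole-2-carboxylate, via (E)-1-nitropentacos-1-ene 8 (not isolated), via Michael adduct 9 (not isolated), via 4-nitro-1-pyrroline 10 (not isolated), via 2H-pyrrole tautomer 11 (not isolated)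
Conditions: 7 (1.1 equiv), DBU (2.2 equiv), THF, 0 °C → rt, 16 h
Reagents that add atoms: none
Why: In this Barton–Zard pyrrole synthesis DBU eliminates acetic acid to give the (E)-nitroalkene, the isocyanoacetate anion adds to it in an intermolecular Michael reaction (new C2–C3 bond, chain at C3 next to the ester), the nitronate closes 5-endo-dig onto the isocyanide carbon, and loss of nitrite followed by tautomerisation gives the aromatic pyrrole, erasing all transient stereocentres.

**Compound list**
1 | tetracosanoic acid (lignoceric acid) | CCCCCCCCCCCCCCCCCCCCCCCC(=O)O | starting material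
2 | tetracosan-1-ol | CCCCCCCCCCCCCCCCCCCCCCCCO | intermediate
3 | tetracosanal | CCCCCCCCCCCCCCCCCCCCCCCC=O | intermediate
4 | nitromethane | C[N+](=O)[O-] | starting material
5 | rac-1-nitropentacosan-2-ol | CCCCCCCCCCCCCCCCCCCCCCCC(O)C[N+](=O)[O-] | intermediate
6 | rac-1-nitropentacosan-2-yl acetate | CCCCCCCCCCCCCCCCCCCCCCCC(OC(C)=O)C[N+](=O)[O-] | intermediate
7 | methyl isocyanoacetate | [C-]#[N+]CC(=O)OC | starting material
8 | (E)-1-nitropentacos-1-ene | CCCCCCCCCCCCCCCCCCCCCCC/C=C/[N+](=O)[O-] | intermediate (not isolated)
9 | methyl 2-isocyano-3-(nitromethyl)hexacosanoate (Michael adduct, racemic diastereomer mixture) | CCCCCCCCCCCCCCCCCCCCCCCC(C[N+](=O)[O-])C([N+]#[C-])C(=O)OC | intermediate (not isolated)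
10 | methyl 4-nitro-3-tricosyl-3,4-dihydro-2H-pyrrole-2-carboxylate (racemic diastereomer mixture) | CCCCCCCCCCCCCCCCCCCCCCCC1C(C(=O)OC)N=CC1[N+](=O)[O-] | intermediate (not isolated)
11 | methyl 3-tricosyl-2H-pyrrole-2-carboxylate (racemic) | CCCCCCCCCCCCCCCCCCCCCCCC1=CC=NC1C(=O)OC | intermediate (not isolated)
12 | methyl 3-tricosyl-1H-pyrrole-2-carboxylate | CCCCCCCCCCCCCCCCCCCCCCCc1cc[nH]c1C(=O)OC | target

**Totals**
Total step count: 5. Longest linear sequence: 5 steps (1 → 2 → 3 → 5 → 6 → 12).

**Steps most likely to fail, with fallbacks**

Step 5 (Barton–Zard annulation) is the most exposed: the unhindered aliphatic nitroalkene can oligomerise under DBU before the isocyanoacetate captures it. The fallback sets out from tetracosanal 3 and builds the pyrrole by a tosylglycinate annulation. Vinylmagnesium bromide (THF, 0 °C) gives hexacos-1-en-3-ol F1, and Dess–Martin periodinane (CH2Cl2, rt) gives hexacos-1-en-3-one F2. Commercial methyl N-tosylglycinate with DBU in THF adds by aza-Michael reaction and closes by intramolecular aldol to methyl 3-hydroxy-1-(4-methylbenzenesulfonyl)-3-tricosylpyrrolidine-2-carboxylate F3. POCl3/pyridine dehydrates this to methyl 1-(4-methylbenzenesulfonyl)-3-tricosyl-2,5-dihydro-1H-pyrrole-2-carboxylate F4. DBU in refluxing toluene then expels 4-methylbenzenesulfinate with aromatisation, and the sequence comes back to the route at 12.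

Step 3 (Henry reaction) can suffer from poor solubility of the waxy aldehyde, retro-nitroaldol and aldehyde self-condensation. The fallback sets out from tetracosanoic acid 1 and avoids the aldehyde altogether. Carbonyldiimidazole (THF, 50 °C) gives 1-(1H-imidazol-1-yl)tetracosan-1-one F5. C-acylation of the potassium nitronate of nitromethane (MeNO2, KOt-Bu, DMSO/THF, rt) gives 1-nitropentacosan-2-one F6. NaBH4 (THF/MeOH, 0 °C) reduces the ketone, and the sequence comes back to the route at 5.

Step 2 (oxidation to the aldehyde) can stall because 2 is poorly soluble, and the aldehyde is prone to air oxidation and trimerisation if handled slowly. The fallback sets out from tetracosanoic acid 1 and reaches the aldehyde by partial reduction instead of oxidation. Oxalyl chloride with catalytic DMF (CH2Cl2) gives tetracosanoyl chloride F7. N,O-dimethylhydroxylamine hydrochloride and Et3N give N-methoxy-N-methyltetracosanamide F8. LiAlH4 (THF, 0 °C, KHSO4 work-up) stops at the aldehyde through the chelated tetrahedral intermediate, and the sequence comes back to the route at 3.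

**Further compounds**
F1 | step 5 | hexacos-1-en-3-ol (racemic) | CCCCCCCCCCCCCCCCCCCCCCCC(O)C=C
F2 | step 5 | hexacos-1-en-3-one | CCCCCCCCCCCCCCCCCCCCCCCC(=O)C=C
F3 | step 5 | methyl 3-hydroxy-1-(4-methylbenzenesulfonyl)-3-tricosylpyrrolidine-2-carboxylate (racemic diastereomer mixture) | CCCCCCCCCCCCCCCCCCCCCCCC1(O)CCN(S(=O)(=O)c2ccc(C)cc2)C1C(=O)OC
F4 | step 5 | methyl 1-(4-methylbenzenesulfonyl)-3-tricosyl-2,5-dihydro-1H-pyrrole-2-carboxylate (racemic) | CCCCCCCCCCCCCCCCCCCCCCCC1=CCN(S(=O)(=O)c2ccc(C)cc2)C1C(=O)OC
F5 | step 3 | 1-(1H-imidazol-1-yl)tetracosan-1-one | CCCCCCCCCCCCCCCCCCCCCCCC(=O)n1ccnc1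
F6 | step 3 | 1-nitropentacosan-2-one | CCCCCCCCCCCCCCCCCCCCCCCC(=O)C[N+](=O)[O-]
F7 | step 2 | tetracosanoyl chloride | CCCCCCCCCCCCCCCCCCCCCCCC(Cl)=O
F8 | step 2 | N-methoxy-N-methyltetracosanamide | CCCCCCCCCCCCCCCCCCCCCCCC(=O)N(C)OC
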